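**Strategy**

Both halves share one resorcinol-type carbocycle (O at C6 and C8, bridge carbon at C7, methyl at C5, pyran fusion at C4a–C8a), so each is made by a Danheiser benzannulation of a pyranyl diazo ketone with a siloxyalkyne. The key step builds the carbocycle of the quinone-methide half last: the vinylketene from a 2-methoxy-5,6-dihydro-2H-pyranyl diazo ketone (C8, C5, C4a=C8a) and a siloxyalkyne bearing the finished isochromanone (C7, C6) unite both halves in one operation; the C1 acetal later releases the quinone methide. Ethyl (R)-3-hydroxybutanoate furnishes C3/C4 of both halves, (S)-Roche ester the bridging CH(CH3).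

Key step: step 19

Remark on numbering: atoms are numbered as in citrinin (O2, C1, C3, C4, C4a, C5–C8, C8a), with primes for the lactone half.
Assumption: the 6-hydroxy-8-oxo and 8-hydroxy-6-oxo forms of the quinone methide are freely interconverting tautomers, and anomeric or transient stereocentres at C1, C5 and C8a need no control because these atoms end up sp2.

**Route**

Step 1
Reactants: 1 ethyl (R)-3-hydroxybutanoate
Product: 2 ethyl (2R,3R)-3-hydroxy-2-methylbutanoate
Conditions: LDA (2.2 equiv), THF, −78 → −20 °C; MeI, DMPU, −78 → 0 °C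
Reagents that add atoms: iodomethane CI
Why: Fráter–Seebach alkylation: the chelated alkoxide–enolate dianion should be methylated anti to the C3 methyl group, setting the anti (2R,3R) pair that becomes C3/C4 of both halves.

Step 2
Reactants: 2 ethyl (2R,3R)-3-hydroxy-2-methylbutanoate
Product: 3 ethyl (2R,3R)-3-acetoxy-2-methylbutanoate
Conditions: Ac2O, pyridine, DMAP (cat.), CH2Cl2, 0 → 25 °C
Reagents that add atoms: acetic anhydride CC(=O)OC(C)=O
Why: Standard O-acetylation installs the two carbons (future C1 and C8a) needed for the lactone without touching either stereocentre.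

Step 3
Reactants: 3 ethyl (2R,3R)-3-acetoxy-2-methylbutanoate
Product: 4 (5R,6R)-4-hydroxy-5,6-dimethyl-5,6-dihydro-2H-pyran-2-one
Conditions: LiHMDS (3 equiv), THF, −78 → −20 °C; then 1 M HCl
Reagents that add atoms: none
Why: Intramolecular Claisen (Dieckmann-type) condensation: the kinetically formed acetate enolate attacks the ethyl ester to close the six-membered β-keto lactone, which is held as its enolate until the quench.

Step 4
Reactants: 4 (5R,6R)-4-hydroxy-5,6-dimethyl-5,6-dihydro-2H-pyran-2-one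
Product: 5 (2R,3R)-2,3-dimethyl-6-oxo-3,6-dihydro-2H-pyran-4-yl trifluoromethanesulfonate
Conditions: Tf2O, Et3N, CH2Cl2, −78 °C
Reagents that add atoms: trifluoromethanesulfonic anhydride O=S(=O)(OS(=O)(=O)C(F)(F)F)C(F)(F)F
Why: O-sulfonylation of the vinylogous acid gives the enol triflate that activates C4a for carbonylative coupling in both branches.

Step 5
Reactants: 5 (2R,3R)-2,3-dimethyl-6-oxo-3,6-dihydro-2H-pyran-4-yl trifluoromethanesulfonate
Product: 6 (5S,6R)-5,6-dimethyl-4-propanoyl-5,6-dihydro-2H-pyran-2-one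
Conditions: Pd(PPh3)4 (5 mol %), LiCl, CO (1 atm), Et4Sn, THF, 60 °C
Reagents that add atoms: carbon monoxide [C-]#[O+]; tetraethylstannane CC[Sn](CC)(CC)CC
Why: Carbonylative Stille coupling: oxidative addition of the enol triflate, CO insertion and ethyl transfer from tin should give the ethyl enone while leaving the lactone and both stereocentres alone.

Step 6
Reactants: 6 (5S,6R)-5,6-dimethyl-4-propanoyl-5,6-dihydro-2H-pyran-2-one
Product: 8 (5S,6R)-4-(2-diazopropanoyl)-5,6-dimethyl-5,6-dihydro-2H-pyran-2-one, via trifluoroacetyl diketone 7 (not isolated)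
Conditions: LiHMDS, THF, −78 °C; CF3CO2CH2CF3; then MsN3, Et3N, H2O, MeCN, 25 °C
Reagents that add atoms: 2,2,2-trifluoroethyl trifluoroacetate O=C(OCC(F)(F)F)C(F)(F)F; methanesulfonyl azide CS(=O)(=O)N=[N+]=[N-]
Why: Detrifluoroacetylative diazo transfer: the kinetic enolate at the ethyl CH2 is trifluoroacetylated and the activated methine accepts the diazo group with loss of the trifluoroacetyl group, which avoids diazoalkane acylation and its cycloaddition to the enoate.

Step 7
Reactants: 5 (2R,3R)-2,3-dimethyl-6-oxo-3,6-dihydro-2H-pyran-4-yl trifluoromethanesulfonate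
Product: 9 (2R,3R)-6-hydroxy-2,3-dimethyl-3,6-dihydro-2H-pyran-4-yl trifluoromethanesulfonate (lactol; anomeric mixture)
Conditions: DIBAL-H (1.05 equiv), CH2Cl2, −78 °C; Rochelle salt work-up
Reagents that add atoms: none
Why: 1,2-Reduction of the unsaturated lactone should stop at the aluminium hemiacetal at −78 °C, bringing C1 to the aldehyde oxidation level that the quinone methide needs.

Step 8
Reactants: 9 (2R,3R)-6-hydroxy-2,3-dimethyl-3,6-dihydro-2H-pyran-4-yl trifluoromethanesulfonate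
Product: 10 (2R,3R)-6-methoxy-2,3-dimethyl-3,6-dihydro-2H-pyran-4-yl trifluoromethanesulfonate (anomeric mixture)
Conditions: MeOH, PPTS (cat.), 25 °C
Reagents that add atoms: methanol CO
Why: Fischer-type acetalisation through the allylic oxocarbenium ion, which is trapped at C1 because the other allylic terminus carries the triflate; the methyl acetal fixes the pyran ring and stores the leaving group for the end game.

Step 9
Reactants: 10 (2R,3R)-6-methoxy-2,3-dimethyl-3,6-dihydro-2H-pyran-4-yl trifluoromethanesulfonate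
Product: 11 1-[(5S,6R)-2-methoxy-5,6-dimethyl-5,6-dihydro-2H-pyran-4-yl]propan-1-one
Conditions: Pd(PPh3)4 (5 mol %), LiCl, CO (1 atm), Et4Sn, THF, 60 °C
Reagents that add atoms: carbon monoxide [C-]#[O+]; tetraethylstannane CC[Sn](CC)(CC)CC
Why: Carbonylative Stille coupling as in step 5; the allylic methyl acetal is a poor leaving group for Pd(0) and should survive.

Step 10
Reactants: 11 1-[(5S,6R)-2-methoxy-5,6-dimethyl-5,6-dihydro-2H-pyran-4-yl]propan-1-one
Product: 13 2-diazo-1-[(5S,6R)-2-methoxy-5,6-dimethyl-5,6-dihydro-2H-pyran-4-yl]propan-1-one, via trifluoroacetyl diketone 12 (not isolated)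
Conditions: LiHMDS, THF, −78 °C; CF3CO2CH2CF3; then MsN3, Et3N, H2O, MeCN, 25 °C
Reagents that add atoms: 2,2,2-trifluoroethyl trifluoroacetate O=C(OCC(F)(F)F)C(F)(F)F; methanesulfonyl azide CS(=O)(=O)N=[N+]=[N-]
Why: Detrifluoroacetylative diazo transfer as in step 6; the conditions are basic throughout, so the acetal is not at risk.

Step 11
Reactants: 14 methyl (S)-3-hydroxy-2-methylpropanoate (Roche ester)
Product: 15 methyl (S)-3-(tert-butyldimethylsilyloxy)-2-methylpropanoate
Conditions: TBSCl, imidazole, DMF, 25 °C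
Reagents that add atoms: tert-butyldimethylsilyl chloride CC(C)(C)[Si](C)(C)Cl
Why: Standard silylation protects the primary alcohol for the strongly basic ynolate chemistry.

Step 12
Reactants: 15 methyl (S)-3-(tert-butyldimethylsilyloxy)-2-methylpropanoate
Product: 17 tert-butyldimethyl{[(2R)-2-methyl-4-(triisopropylsilyloxy)but-3-yn-1-yl]oxy}silane, via lithium ynolate 16 (not isolated)
Conditions: CH2Br2, LiTMP, THF, −78 °C; 15; then LiHMDS, n-BuLi, −78 → 25 °C; then i-Pr3SiCl, 0 °C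
Reagents that add atoms: dibromomethane BrCBr; chlorotriisopropylsilane CC(C)[Si](Cl)(C(C)C)C(C)C
Why: Kowalski ester-to-ynolate rearrangement: the stereogenic carbon migrates with retention in the bromo-carbenoid enolate, and the bulky silyl chloride traps the ynolate on oxygen.

Step 13
Reactants: 8 (5S,6R)-4-(2-diazopropanoyl)-5,6-dimethyl-5,6-dihydro-2H-pyran-2-one; 17 tert-butyldimethyl{[(2R)-2-methyl-4-(triisopropylsilyloxy)but-3-yn-1-yl]oxy}silane
Product: 22 (3R,4S)-7-[(2R)-1-(tert-butyldimethylsilyloxy)propan-2-yl]-8-hydroxy-3,4,5-trimethyl-6-(triisopropylsilyloxy)isochroman-1-one, via vinylketene 18 (not isolated), via vinylcyclobutenone 19 (not isolated), via dienylketene 20 (not isolated), via cyclohexadienone 21 (not isolated)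
Conditions: hν (medium-pressure Hg lamp, Pyrex), ClCH2CH2Cl, 25 °C; then 80 °C
Reagents that add atoms: none
Why: Danheiser benzannulation (photo-Wolff rearrangement, regiospecific ketene–ynol ether [2+2], 4π opening, 6π closure, tautomerisation) should build the aromatic ring of the lactone half with OH at C8′, the bridge at C7′, OSi at C6′ and methyl at C5′, creating no stereocentre and leaving the existing ones untouched.

Step 14
Reactants: 22 (3R,4S)-7-[(2R)-1-(tert-butyldimethylsilyloxy)propan-2-yl]-8-hydroxy-3,4,5-trimethyl-6-(triisopropylsilyloxy)isochroman-1-one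
Product: 23 (3R,4S)-7-[(2R)-1-(tert-butyldimethylsilyloxy)propan-2-yl]-3,4,5-trimethyl-6,8-bis(triisopropylsilyloxy)isochroman-1-one
Conditions: TIPSOTf, 2,6-lutidine, CH2Cl2, 0 → 25 °C
Reagents that add atoms: triisopropylsilyl trifluoromethanesulfonate CC(C)[Si](OS(=O)(=O)C(F)(F)F)(C(C)C)C(C)C
Why: Silylation of the chelated phenol prevents lactol formation and over-oxidation at the aldehyde stage and later acylation by ketenes.

Step 15
Reactants: 23 (3R,4S)-7-[(2R)-1-(tert-butyldimethylsilyloxy)propan-2-yl]-3,4,5-trimethyl-6,8-bis(triisopropylsilyloxy)isochroman-1-one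
Product: 24 (3R,4S)-7-[(2R)-1-hydroxypropan-2-yl]-3,4,5-trimethyl-6,8-bis(triisopropylsilyloxy)isochroman-1-one
Conditions: CSA (0.1 equiv), MeOH/CH2Cl2, 0 °C
Reagents that add atoms: none
Why: Acid-catalysed methanolysis should remove the primary alkyl TBS ether selectively, since aryl TIPS ethers are much more stable to acid.

Step 16
Reactants: 24 (3R,4S)-7-[(2R)-1-hydroxypropan-2-yl]-3,4,5-trimethyl-6,8-bis(triisopropylsilyloxy)isochroman-1-one
Product: 25 (2R)-2-[(3R,4S)-3,4,5-trimethyl-1-oxo-6,8-bis(triisopropylsilyloxy)isochroman-7-yl]propanal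
Conditions: Dess–Martin periodinane, NaHCO3, CH2Cl2, 0 °C
Reagents that add atoms: none
Why: Buffered Dess–Martin oxidation is neutral, and the 2,6-bis(silyloxy)aryl group twists out of conjugation, which disfavours enolisation of the α-aryl aldehyde.

Step 17
Reactants: 25 (2R)-2-[(3R,4S)-3,4,5-trimethyl-1-oxo-6,8-bis(triisopropylsilyloxy)isochroman-7-yl]propanal
Product: 26 (3R,4S)-7-[(2S)-but-3-yn-2-yl]-3,4,5-trimethyl-6,8-bis(triisopropylsilyloxy)isochroman-1-one
Conditions: dimethyl (1-diazo-2-oxopropyl)phosphonate, K2CO3, MeOH, 0 → 25 °C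
Reagents that add atoms: dimethyl (1-diazo-2-oxopropyl)phosphonate CC(=O)C(=[N+]=[N-])P(=O)(OC)OC
Why: Seyferth–Gilbert homologation in the Ohira–Bestmann variant converts the aldehyde into the terminal alkyne under mild base (the descriptor changes only through CIP priorities); any aryl silyl group lost here is restored in step 18.

Step 18
Reactants: 26 (3R,4S)-7-[(2S)-but-3-yn-2-yl]-3,4,5-trimethyl-6,8-bis(triisopropylsilyloxy)isochroman-1-one
Product: 28 (3R,4S)-3,4,5-trimethyl-6,8-bis(triisopropylsilyloxy)-7-[(2S)-4-(triisopropylsilyloxy)but-3-yn-2-yl]isochroman-1-one, via lithium ynolate 27 (not isolated)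
Conditions: LiHMDS, THF, −78 °C; t-BuOOLi (from t-BuOOH and LiHMDS), −78 → 0 °C; then TIPSOTf, −78 → 0 °C
Reagents that add atoms: lithium tert-butyl peroxide [Li+].[O-]OC(C)(C)C; triisopropylsilyl trifluoromethanesulfonate CC(C)[Si](OS(=O)(=O)C(F)(F)F)(C(C)C)C(C)C
Why: Julia-type oxidation of the lithium acetylide by the lithium peroxide oxenoid gives the ynolate, which the bulky silyl triflate traps on oxygen; the lactone is a hindered, electron-rich 2,6-disubstituted benzoate that should resist the non-nucleophilic base at low temperature.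

Step 19
Reactants: 13 2-diazo-1-[(5S,6R)-2-methoxy-5,6-dimethyl-5,6-dihydro-2H-pyran-4-yl]propan-1-one; 28 (3R,4S)-3,4,5-trimethyl-6,8-bis(triisopropylsilyloxy)-7-[(2S)-4-(triisopropylsilyloxy)but-3-yn-2-yl]isochroman-1-one
Product: 33 (3R,4S)-7-{1-[(3R,4S)-8-hydroxy-1-methoxy-3,4,5-trimethyl-6-(triisopropylsilyloxy)isochroman-7-yl]ethyl}-3,4,5-trimethyl-6,8-bis(triisopropylsilyloxy)isochroman-1-one (bridging centre as in 28; C1 anomers), via vinylketene 29 (not isolated), via vinylcyclobutenone 30 (not isolated), via dienylketene 31 (not isolated), via cyclohexadienone 32 (not isolated)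
Conditions: 13 (1.5 equiv), hν (medium-pressure Hg lamp, Pyrex), ClCH2CH2Cl, 25 °C; then 80 °C; Et3N-buffered chromatography
Reagents that add atoms: none
Why: Irradiation triggers the Wolff rearrangement of 13 (1,2-shift of the dihydropyranyl group) to vinylketene 29, whose electrophilic carbonyl carbon (future C8) is attacked by the nucleophilic non-oxygenated carbon of siloxyalkyne 28 (future C7) in a [2+2] cycloaddition to cyclobutenone 30, and thermal 4π ring opening then gives dienylketene 31. The closest known reaction type is the Danheiser benzannulation of α′-diazo enones with siloxyalkynes. The one ring formed is closed by 6π-electrocyclisation of 31 (C8–C8a bond) to dienone 32, which tautomerises to the phenol. No lasting stereocentre is created (C8a is planarised and C1 stays an inconsequential anomeric mixture), and the bridging, C3/C4 and C3′/C4′ centres are not touched under these neutral conditions. The step needs regiocontrol, secured by the polarisation of ketene and ynol ether, which places OSi at C6, the bridge at C7 and the methyl at C5, and it needs Wolff migration in preference to a 1,2-hydrogen shift, which photolysis of the diazo enone favours. The methoxy acetal at C1 carries the oxidation level of the quinone methide through the step.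

Step 20
Reactants: 33 (3R,4S)-7-{1-[(3R,4S)-8-hydroxy-1-methoxy-3,4,5-trimethyl-6-(triisopropylsilyloxy)isochroman-7-yl]ethyl}-3,4,5-trimethyl-6,8-bis(triisopropylsilyloxy)isochroman-1-one
Product: 35 dicitrinone H, via tetraol acetal 34 (not isolated)
Conditions: HF·pyridine, pyridine/THF, 0 → 25 °C; aqueous work-up at pH 3
Reagents that add atoms: none
Why: Fluoride cleaves the three silyl ethers, and the freed 6,8-dihydroxy-1-methoxyisochroman should ionise at C1 with phenol assistance and lose methanol to give the vinylogous-acid quinone methide, a change the lactone half cannot undergo.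

**Compound list**

1 | ethyl (R)-3-hydroxybutanoate | O[C@H](C)CC(=O)OCC | starting material
2 | ethyl (2R,3R)-3-hydroxy-2-methylbutanoate | O[C@H](C)[C@@H](C)C(=O)OCC | intermediate
3 | ethyl (2R,3R)-3-acetoxy-2-methylbutanoate | CC(=O)O[C@H](C)[C@@H](C)C(=O)OCC | intermediate
4 | (5R,6R)-4-hydroxy-5,6-dimethyl-5,6-dihydro-2H-pyran-2-one (enol form of the β-keto-δ-lactone) | O1[C@H](C)[C@@H](C)C(O)=CC1=O | intermediate
5 | (2R,3R)-2,3-dimethyl-6-oxo-3,6-dihydro-2H-pyran-4-yl trifluoromethanesulfonate | O1[C@H](C)[C@@H](C)C(OS(=O)(=O)C(F)(F)F)=CC1=O | intermediate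
6 | (5S,6R)-5,6-dimethyl-4-propanoyl-5,6-dihydro-2H-pyran-2-one | O1[C@H](C)[C@@H](C)C(C(=O)CC)=CC1=O | intermediate
7 | (5S,6R)-5,6-dimethyl-4-(4,4,4-trifluoro-2-methyl-3-oxobutanoyl)-5,6-dihydro-2H-pyran-2-one (not isolated) | O1[C@H](C)[C@@H](C)C(C(=O)C(C)C(=O)C(F)(F)F)=CC1=O | intermediate
8 | (5S,6R)-4-(2-diazopropanoyl)-5,6-dimethyl-5,6-dihydro-2H-pyran-2-one | O1[C@H](C)[C@@H](C)C(C(=O)C(C)=[N+]=[N-])=CC1=O | intermediate
9 | (2R,3R)-6-hydroxy-2,3-dimethyl-3,6-dihydro-2H-pyran-4-yl trifluoromethanesulfonate (lactol, anomers) | O1[C@H](C)[C@@H](C)C(OS(=O)(=O)C(F)(F)F)=CC1O | intermediate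
10 | (2R,3R)-6-methoxy-2,3-dimethyl-3,6-dihydro-2H-pyran-4-yl trifluoromethanesulfonate (anomers) | O1[C@H](C)[C@@H](C)C(OS(=O)(=O)C(F)(F)F)=CC1OC | intermediate
11 | 1-[(5S,6R)-2-methoxy-5,6-dimethyl-5,6-dihydro-2H-pyran-4-yl]propan-1-one | O1[C@H](C)[C@@H](C)C(C(=O)CC)=CC1OC | intermediate
12 | 4,4,4-trifluoro-1-[(5S,6R)-2-methoxy-5,6-dimethyl-5,6-dihydro-2H-pyran-4-yl]-2-methylbutane-1,3-dione (not isolated) | O1[C@H](C)[C@@H](C)C(C(=O)C(C)C(=O)C(F)(F)F)=CC1OC | intermediate
13 | 2-diazo-1-[(5S,6R)-2-methoxy-5,6-dimethyl-5,6-dihydro-2H-pyran-4-yl]propan-1-one | O1[C@H](C)[C@@H](C)C(C(=O)C(C)=[N+]=[N-])=CC1OC | intermediate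
14 | methyl (S)-3-hydroxy-2-methylpropanoate (Roche ester) | OC[C@H](C)C(=O)OC | starting material
15 | methyl (S)-3-(tert-butyldimethylsilyloxy)-2-methylpropanoate | CC(C)(C)[Si](C)(C)OC[C@H](C)C(=O)OC | intermediate
16 | lithium (R)-4-(tert-butyldimethylsilyloxy)-3-methylbut-1-yn-1-olate (not isolated) | CC(C)(C)[Si](C)(C)OC[C@H](C)C#C[O-].[Li+] | intermediate
17 | tert-butyldimethyl{[(2R)-2-methyl-4-(triisopropylsilyloxy)but-3-yn-1-yl]oxy}silane | CC(C)(C)[Si](C)(C)OC[C@H](C)C#CO[Si](C(C)C)(C(C)C)C(C)C | intermediate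
18 | vinylketene: 2-[(2R,3S)-2,3-dimethyl-6-oxo-3,6-dihydro-2H-pyran-4-yl]prop-1-en-1-one (not isolated) | O1[C@H](C)[C@@H](C)C(C(C)=C=O)=CC1=O | intermediate
19 | vinylcyclobutenone: 4-methyl-4-(pyranonyl)-3-(triisopropylsilyloxy)-2-[(R)-1-(TBS-oxy)propan-2-yl]cyclobut-2-en-1-one, ring centres as in 8 (not isolated) | O1[C@H](C)[C@@H](C)C(C2(C)C(=O)C([C@@H](C)CO[Si](C)(C)C(C)(C)C)=C2O[Si](C(C)C)(C(C)C)C(C)C)=CC1=O | intermediate
20 | dienylketene from ring opening of 19 (not isolated) | O1[C@H](C)[C@@H](C)C(C(C)=C(O[Si](C(C)C)(C(C)C)C(C)C)C([C@@H](C)CO[Si](C)(C)C(C)(C)C)=C=O)=CC1=O | intermediate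
21 | cyclohexa-2,4-dienone tautomer of 22 with sp3 C8a′ (not isolated) | O1[C@H](C)[C@@H](C)C2=C(C)C(O[Si](C(C)C)(C(C)C)C(C)C)=C([C@@H](C)CO[Si](C)(C)C(C)(C)C)C(=O)C2C1=O | intermediate
22 | (3R,4S)-7-[(2R)-1-(tert-butyldimethylsilyloxy)propan-2-yl]-8-hydroxy-3,4,5-trimethyl-6-(triisopropylsilyloxy)isochroman-1-one | O1[C@H](C)[C@@H](C)c2c(C)c(O[Si](C(C)C)(C(C)C)C(C)C)c([C@@H](C)CO[Si](C)(C)C(C)(C)C)c(O)c2C1=O | intermediate
23 | (3R,4S)-7-[(2R)-1-(tert-butyldimethylsilyloxy)propan-2-yl]-3,4,5-trimethyl-6,8-bis(triisopropylsilyloxy)isochroman-1-one | O1[C@H](C)[C@@H](C)c2c(C)c(O[Si](C(C)C)(C(C)C)C(C)C)c([C@@H](C)CO[Si](C)(C)C(C)(C)C)c(O[Si](C(C)C)(C(C)C)C(C)C)c2C1=O | intermediate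
24 | (3R,4S)-7-[(2R)-1-hydroxypropan-2-yl]-3,4,5-trimethyl-6,8-bis(triisopropylsilyloxy)isochroman-1-one | O1[C@H](C)[C@@H](C)c2c(C)c(O[Si](C(C)C)(C(C)C)C(C)C)c([C@@H](C)CO)c(O[Si](C(C)C)(C(C)C)C(C)C)c2C1=O | intermediate
25 | (2R)-2-[(3R,4S)-3,4,5-trimethyl-1-oxo-6,8-bis(triisopropylsilyloxy)isochroman-7-yl]propanal | O1[C@H](C)[C@@H](C)c2c(C)c(O[Si](C(C)C)(C(C)C)C(C)C)c([C@@H](C)C=O)c(O[Si](C(C)C)(C(C)C)C(C)C)c2C1=O | intermediate
26 | (3R,4S)-7-[(2S)-but-3-yn-2-yl]-3,4,5-trimethyl-6,8-bis(triisopropylsilyloxy)isochroman-1-one | O1[C@H](C)[C@@H](C)c2c(C)c(O[Si](C(C)C)(C(C)C)C(C)C)c([C@@H](C)C#C)c(O[Si](C(C)C)(C(C)C)C(C)C)c2C1=O | intermediate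
27 | lithium ynolate of 26: lithium (3S)-3-[(3R,4S)-3,4,5-trimethyl-1-oxo-6,8-bis(triisopropylsilyloxy)isochroman-7-yl]but-1-yn-1-olate (not isolated) | O1[C@H](C)[C@@H](C)c2c(C)c(O[Si](C(C)C)(C(C)C)C(C)C)c([C@@H](C)C#C[O-])c(O[Si](C(C)C)(C(C)C)C(C)C)c2C1=O.[Li+] | intermediate
28 | (3R,4S)-3,4,5-trimethyl-6,8-bis(triisopropylsilyloxy)-7-[(2S)-4-(triisopropylsilyloxy)but-3-yn-2-yl]isochroman-1-one | O1[C@H](C)[C@@H](C)c2c(C)c(O[Si](C(C)C)(C(C)C)C(C)C)c([C@@H](C)C#CO[Si](C(C)C)(C(C)C)C(C)C)c(O[Si](C(C)C)(C(C)C)C(C)C)c2C1=O | intermediate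
29 | vinylketene: 2-[(5S,6R)-2-methoxy-5,6-dimethyl-5,6-dihydro-2H-pyran-4-yl]prop-1-en-1-one (not isolated) | O1[C@H](C)[C@@H](C)C(C(C)=C=O)=CC1OC | intermediate
30 | vinylcyclobutenone: 2-[1-(isochromanonyl)ethyl]-4-methyl-4-(2-methoxydihydropyranyl)-3-(triisopropylsilyloxy)cyclobut-2-en-1-one, centres as in 13 and 28 (not isolated) | O1[C@H](C)[C@@H](C)c2c(C)c(O[Si](C(C)C)(C(C)C)C(C)C)c([C@@H](C)C3=C(O[Si](C(C)C)(C(C)C)C(C)C)C(C)(C4=CC(OC)O[C@H](C)[C@H]4C)C3=O)c(O[Si](C(C)C)(C(C)C)C(C)C)c2C1=O | intermediate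
31 | dienylketene from ring opening of 30 (not isolated) | O1[C@H](C)[C@@H](C)c2c(C)c(O[Si](C(C)C)(C(C)C)C(C)C)c([C@@H](C)C(=C=O)C(O[Si](C(C)C)(C(C)C)C(C)C)=C(C)C3=CC(OC)O[C@H](C)[C@H]3C)c(O[Si](C(C)C)(C(C)C)C(C)C)c2C1=O | intermediate
32 | cyclohexa-2,4-dienone tautomer of 33 with sp3 C8a (not isolated) | O1[C@H](C)[C@@H](C)c2c(C)c(O[Si](C(C)C)(C(C)C)C(C)C)c([C@@H](C)C3=C(O[Si](C(C)C)(C(C)C)C(C)C)C(C)=C4C(C(OC)O[C@H](C)[C@H]4C)C3=O)c(O[Si](C(C)C)(C(C)C)C(C)C)c2C1=O | intermediate
33 | (3R,4S)-7-{1-[(3R,4S)-8-hydroxy-1-methoxy-3,4,5-trimethyl-6-(triisopropylsilyloxy)isochroman-7-yl]ethyl}-3,4,5-trimethyl-6,8-bis(triisopropylsilyloxy)isochroman-1-one (bridging centre as in 28) | O1[C@H](C)[C@@H](C)c2c(C)c(O[Si](C(C)C)(C(C)C)C(C)C)c([C@@H](C)c3c(O)c4C(OC)O[C@H](C)[C@@H](C)c4c(C)c3O[Si](C(C)C)(C(C)C)C(C)C)c(O[Si](C(C)C)(C(C)C)C(C)C)c2C1=O | intermediate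
34 | (3R,4S)-7-{1-[(3R,4S)-6,8-dihydroxy-1-methoxy-3,4,5-trimethylisochroman-7-yl]ethyl}-6,8-dihydroxy-3,4,5-trimethylisochroman-1-one (not isolated) | O1[C@H](C)[C@@H](C)c2c(C)c(O)c([C@@H](C)c3c(O)c4C(OC)O[C@H](C)[C@@H](C)c4c(C)c3O)c(O)c2C1=O | intermediate
35 | dicitrinone H: (3R,4S) quinone-methide half and (3R,4S) lactone half joined by an (R)-CH(CH3) bridge, 6-hydroxy-8-oxo tautomer | CC1=C2C(=CO[C@H](C)[C@H]2C)C(=O)C([C@H](C)c2c(O)c(C)c3c(c2O)C(=O)O[C@H](C)[C@H]3C)=C1O | target

**Step count and risks**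

Total step count: 20. Longest linear sequence: 14 steps (steps 1–6, then 13–20).

Steps most likely to fail:

1. Step 19 (key benzannulation). The excited diazo ketone may undergo a 1,2-hydrogen shift or other carbene chemistry instead of Wolff rearrangement, and the aryl lactone chromophore of 28 may absorb the light or degrade. The fallback generates the same vinylketene without light or a diazo compound. It sets out from triflate 10: Pd-catalysed Negishi coupling with the Reformatsky reagent of methyl 2-bromopropanoate would give methyl 2-[(5S,6R)-2-methoxy-5,6-dimethyl-5,6-dihydro-2H-pyran-4-yl]propanoate F1. Saponification with LiOH would give 2-[(5S,6R)-2-methoxy-5,6-dimethyl-5,6-dihydro-2H-pyran-4-yl]propanoic acid F2, and Ghosez's reagent would give 2-[(5S,6R)-2-methoxy-5,6-dimethyl-5,6-dihydro-2H-pyran-4-yl]propanoyl chloride F3. Slow addition of Et3N to F3 and 28 in toluene at 80 °C would form the ketene by dehydrochlorination. The fallback comes back to the route at vinylketene 29, which continues to 33.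

2. Step 18 (ynolate formation). The lithium acetylide, the lithium peroxide or the lithium tert-butoxide formed may add to the lactone carbonyl or strip aryl silyl groups. The fallback reverses the polarity of the alkyne and sets out from 26: PhI(OH)OTs would give the alkynyl(phenyl)iodonium tosylate F4. CuOTf-catalysed collapse would give the alkynyl tosylate F5. S–O cleavage with MeLi (1 equiv, −78 °C) would release the ynolate, so the fallback comes back at 27, which is silylated to 28 as before.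

3. Step 13 (first benzannulation). The electron-poor, lactone-conjugated vinylketene 18 may cyclise sluggishly, and the enedione lactone 8 may degrade on irradiation. The fallback sets out from 13 and 17: the same benzannulation with the acetal diazo ketone would give the 1-methoxyisochroman-8-ol F6. Hydrolysis (PPTS, aqueous acetone) would give the isochromane-1,8-diol (lactol) F7, and MnO2 oxidation of this benzylic lactol would give the lactone, coming back at 22.

Further compounds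
F1 | step 19 | methyl 2-[(5S,6R)-2-methoxy-5,6-dimethyl-5,6-dihydro-2H-pyran-4-yl]propanoate | O1[C@H](C)[C@@H](C)C(C(C)C(=O)OC)=CC1OC
F2 | step 19 | 2-[(5S,6R)-2-methoxy-5,6-dimethyl-5,6-dihydro-2H-pyran-4-yl]propanoic acid | O1[C@H](C)[C@@H](C)C(C(C)C(=O)O)=CC1OC
F3 | step 19 | 2-[(5S,6R)-2-methoxy-5,6-dimethyl-5,6-dihydro-2H-pyran-4-yl]propanoyl chloride | O1[C@H](C)[C@@H](C)C(C(C)C(=O)Cl)=CC1OC
F4 | step 18 | phenyl{(3R)-3-[(3R,4S)-3,4,5-trimethyl-1-oxo-6,8-bis(triisopropylsilyloxy)isochroman-7-yl]but-1-yn-1-yl}iodonium tosylate | O1[C@H](C)[C@@H](C)c2c(C)c(O[Si](C(C)C)(C(C)C)C(C)C)c([C@@H](C)C#C[I+]c3ccccc3)c(O[Si](C(C)C)(C(C)C)C(C)C)c2C1=O.Cc1ccc(cc1)S(=O)(=O)[O-]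
F5 | step 18 | (3S)-3-[(3R,4S)-3,4,5-trimethyl-1-oxo-6,8-bis(triisopropylsilyloxy)isochroman-7-yl]but-1-yn-1-yl 4-methylbenzenesulfonate | O1[C@H](C)[C@@H](C)c2c(C)c(O[Si](C(C)C)(C(C)C)C(C)C)c([C@@H](C)C#COS(=O)(=O)c3ccc(C)cc3)c(O[Si](C(C)C)(C(C)C)C(C)C)c2C1=O
F6 | step 13 | (3R,4S)-7-[(2R)-1-(tert-butyldimethylsilyloxy)propan-2-yl]-1-methoxy-3,4,5-trimethyl-6-(triisopropylsilyloxy)isochroman-8-ol | O1[C@H](C)[C@@H](C)c2c(C)c(O[Si](C(C)C)(C(C)C)C(C)C)c([C@@H](C)CO[Si](C)(C)C(C)(C)C)c(O)c2C1OC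
F7 | step 13 | (3R,4S)-7-[(2R)-1-(tert-butyldimethylsilyloxy)propan-2-yl]-3,4,5-trimethyl-6-(triisopropylsilyloxy)isochromane-1,8-diol | O1[C@H](C)[C@@H](C)c2c(C)c(O[Si](C(C)C)(C(C)C)C(C)C)c([C@@H](C)CO[Si](C)(C)C(C)(C)C)c(O)c2C1O
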